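**Retrosynthetic overview**
1. Xestin B ⇐ the corresponding C1 aldehyde (oxidation, O-methylation). The only ring, the 1,2-dioxine, is closed once, in step 6.
2. Dioxine ⇐ open-chain C3 peroxide carrying a C4=C5=C6 methoxyallene. Acid-triggered 6-endo O–C6 closure delivers the ketal carbon, its OMe and the cis ring alkene together.
3. C3–O–O stereocentre ⇐ amine-catalysed asymmetric peroxidation of a 2-en-4,5-dienal.
4. Key C3–C4 bond ⇐ γ-lithiated 1-alkyl-1-methoxyallene (a β-acylvinyl anion, i.e. homoenolate-type donor) + the carbonyl carbon of 3-(dimethylamino)acrolein.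
5. Allene ⇐ 1-lithio-1-methoxyallene (masked acyl anion) + 1,12-dibromododecane, then copper-catalysed sorbyl coupling.

Assumption: methoxyallene, (2E,4E)-hexa-2,4-dien-1-yl acetate, 3-(dimethylamino)acrolein and both enantiomers of the diarylprolinol silyl ether are purchased. C1–C6 in the text means the chain from the ester carbon (C1) to the ketal carbon (C6).

**Route**

Step 1
Reactants: 1 methoxyallene (1-methoxypropa-1,2-diene); 2 1,12-dibromododecane
Product: 4 15-bromo-3-methoxypentadeca-1,2-diene, via 1-lithio-1-methoxyallene 3 (not isolated)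
Conditions: n-BuLi, THF, −40 °C; then added to 2 (3 equiv), THF/DMPU, −40 °C → rt
Reagents that add atoms: none
Why: C1 lithiation of methoxyallene gives a masked acyl anion that is alkylated once (SN2) by the dibromide used in excess; no stereocentre is formed.

Step 2
Reactants: 4 15-bromo-3-methoxypentadeca-1,2-diene; 5 (2E,4E)-hexa-2,4-dien-1-yl acetate
Product: 7 (17E,19E)-3-methoxyhenicosa-1,2,17,19-tetraene, via alkylmagnesium bromide 6 (not isolated)
Conditions: Mg, THF, 40 °C; then 5, Li2CuCl4 (3 mol %), THF, −20 → 0 °C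
Reagents that add atoms: none
Why: copper-catalysed Grignard/allylic acetate coupling (Kochi type) occurs at the α-carbon of the sorbyl acetate with retention of the E,E-diene, as in dienyl pheromone syntheses; no stereocentre is formed.

Step 3
Reactants: 7 (17E,19E)-3-methoxyhenicosa-1,2,17,19-tetraene; 8 (E)-3-(dimethylamino)prop-2-enal
Product: 11 (2E,20E,22E)-6-methoxytetracosa-2,4,5,20,22-pentaenal, via γ-lithioallene 9 (not isolated), via lithium alkoxide adduct 10 (not isolated)
Conditions: n-BuLi, THF, −40 °C; 8, −78 °C; then aq NaH2PO4, 0 °C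
Reagents that add atoms: water, O
Why: n-BuLi removes the γ-allenic proton of the 1-alkyl-1-methoxyallene to give a β-acylvinyl anion (homoenolate) equivalent, whose 1,2-addition to the vinylogous formamide and collapse of the amino-carbinol on mild hydrolysis (vinylogous formylation) forms the key C3–C4 bond and the E-enal; the allene axis is racemic and is erased in step 6.

Step 4
Reactants: 12 2,3-dimethylbut-2-ene
Product: 14 2-hydroperoxy-2-methoxypropane, via acetone O-oxide 13 (not isolated)
Conditions: O3, CH2Cl2/MeOH, −78 °C; N2 purge; used as a solution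
Reagents that add atoms: ozone, O=[O+][O-]; methanol, CO
Why: ozonolysis in methanol traps the Criegee carbonyl oxide as the α-methoxy hydroperoxide, the standard preparation of this acid-removable hydroperoxide; no stereocentre is formed.

Step 5
Reactants: 11 (2E,20E,22E)-6-methoxytetracosa-2,4,5,20,22-pentaenal; 14 2-hydroperoxy-2-methoxypropane
Product: 15 (3R,20E,22E)-6-methoxy-3-[(2-methoxypropan-2-yl)peroxy]tetracosa-4,5,20,22-tetraenal
Conditions: (R)-2-{bis[3,5-bis(trifluoromethyl)phenyl](trimethylsilyloxy)methyl}pyrrolidine (15 mol %), 14 (1.5 equiv), toluene, 0 °C, no acid additive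
Reagents that add atoms: none
Why: iminium-catalysed asymmetric oxa-Michael addition (peroxidation) of an enal with an α-alkoxyalkyl hydroperoxide, in which the C(Ar)2OSiMe3 group of the (R)-catalyst blocks one face of the s-trans E-iminium ion so that the hydroperoxide adds to C3 from the open face and sets 3R, while the hindered sp carbon C5 disfavours 1,6-addition.

Step 6
Reactants: 15 (3R,20E,22E)-6-methoxy-3-[(2-methoxypropan-2-yl)peroxy]tetracosa-4,5,20,22-tetraenal
Product: 17 2-[(3R,6S)-6-methoxy-6-[(14E,16E)-octadeca-14,16-dien-1-yl]-3,6-dihydro-1,2-dioxin-3-yl]acetaldehyde, via free hydroperoxide 16 (not isolated)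
Conditions: PPTS (10 mol %), CH2Cl2, 4 Å MS, 0 °C → rt, N2 sweep; chromatography
Reagents that add atoms: none
Why: Proposed new method: PPTS reversibly dissociates the perketal (the reverse of perketal formation) to hydroperoxide 16 and 2-methoxypropene and protonates the central allene carbon C5 anti to the C3 substituent, giving a Z-configured conjugated oxocarbenium ion at C6 that the peroxide oxygen captures 6-endo, so the O–C6 bond, the methoxy ketal and the cis ring alkene form in one event while aldehyde hemiacetal equilibria remain reversible; the closest known reactions are the acid-catalysed addition of hydroperoxides to enol ethers and the 6-endo cycloisomerisation of β-hydroxyallenes to dihydropyrans; C3 is untouched, C6 forms with little control (about 1:1) and the 6S isomer 17 is separated from its C6 epimer by chromatography.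

Step 7
Reactants: 17 2-[(3R,6S)-6-methoxy-6-[(14E,16E)-octadeca-14,16-dien-1-yl]-3,6-dihydro-1,2-dioxin-3-yl]acetaldehyde
Product: 18 2-[(3R,6S)-6-methoxy-6-[(14E,16E)-octadeca-14,16-dien-1-yl]-3,6-dihydro-1,2-dioxin-3-yl]acetic acid
Conditions: NaClO2, NaH2PO4, 2-methylbut-2-ene (excess), t-BuOH/H2O, 0 °C
Reagents that add atoms: sodium chlorite, [Na+].[O-]Cl=O
Why: Pinnick oxidation converts the aldehyde into the acid at buffered pH while the alkene scavenger intercepts HOCl and protects the diene; the peroxide, the cyclic ketal and both stereocentres are not affected.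

Step 8
Reactants: 18 2-[(3R,6S)-6-methoxy-6-[(14E,16E)-octadeca-14,16-dien-1-yl]-3,6-dihydro-1,2-dioxin-3-yl]acetic acid
Product: 19 methyl 2-[(3R,6S)-6-methoxy-6-[(14E,16E)-octadeca-14,16-dien-1-yl]-3,6-dihydro-1,2-dioxin-3-yl]acetate (xestin B)
Conditions: TMSCHN2, toluene/MeOH (4:1), 0 °C
Reagents that add atoms: (trimethylsilyl)diazomethane, C[Si](C)(C)C=[N+]=[N-]
Why: O-methylation of the carboxylic acid with TMSCHN2 in methanol is neutral, so the base-sensitive β-peroxy ester, the ketal and the diene survive and no stereocentre is touched.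

**Compound list**
1 | methoxyallene (1-methoxypropa-1,2-diene) | COC=C=C | starting material
2 | 1,12-dibromododecane | BrCCCCCCCCCCCCBr | starting material
3 | 1-lithio-1-methoxyallene | [Li]C(OC)=C=C | intermediate
4 | 15-bromo-3-methoxypentadeca-1,2-diene | C=C=C(OC)CCCCCCCCCCCCBr | intermediate
5 | (2E,4E)-hexa-2,4-dien-1-yl acetate | C/C=C/C=C/COC(C)=O | starting material
6 | (13-methoxypentadeca-13,14-dien-1-yl)magnesium bromide | C=C=C(OC)CCCCCCCCCCCC[Mg]Br | intermediate
7 | (17E,19E)-3-methoxyhenicosa-1,2,17,19-tetraene | C=C=C(OC)CCCCCCCCCCCCC/C=C/C=C/C | intermediate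
8 | (E)-3-(dimethylamino)prop-2-enal | CN(C)/C=C/C=O | starting material
9 | [(17E,19E)-3-methoxyhenicosa-1,2,17,19-tetraen-1-yl]lithium | [Li]C=C=C(OC)CCCCCCCCCCCCC/C=C/C=C/C | intermediate
10 | lithium (1E,20E,22E)-1-(dimethylamino)-6-methoxytetracosa-1,4,5,20,22-pentaen-3-olate | CN(C)/C=C/C(O[Li])C=C=C(OC)CCCCCCCCCCCCC/C=C/C=C/C | intermediate
11 | (2E,20E,22E)-6-methoxytetracosa-2,4,5,20,22-pentaenal (allene axis racemic) | O=C/C=C/C=C=C(OC)CCCCCCCCCCCCC/C=C/C=C/C | intermediate
12 | 2,3-dimethylbut-2-ene | CC(C)=C(C)C | starting material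
13 | acetone O-oxide | CC(C)=[O+][O-] | intermediate
14 | 2-hydroperoxy-2-methoxypropane | COC(C)(C)OO | intermediate
15 | (3R,20E,22E)-6-methoxy-3-[(2-methoxypropan-2-yl)peroxy]tetracosa-4,5,20,22-tetraenal (both allene-axis diastereomers) | O=CC[C@@H](OOC(C)(C)OC)C=C=C(OC)CCCCCCCCCCCCC/C=C/C=C/C | intermediate
16 | (3R,20E,22E)-3-hydroperoxy-6-methoxytetracosa-4,5,20,22-tetraenal | O=CC[C@@H](OO)C=C=C(OC)CCCCCCCCCCCCC/C=C/C=C/C | intermediate
17 | 2-[(3R,6S)-6-methoxy-6-[(14E,16E)-octadeca-14,16-dien-1-yl]-3,6-dihydro-1,2-dioxin-3-yl]acetaldehyde | C/C=C/C=C/CCCCCCCCCCCCC[C@@]1(OC)C=C[C@@H](CC=O)OO1 | intermediate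
18 | 2-[(3R,6S)-6-methoxy-6-[(14E,16E)-octadeca-14,16-dien-1-yl]-3,6-dihydro-1,2-dioxin-3-yl]acetic acid | C/C=C/C=C/CCCCCCCCCCCCC[C@@]1(OC)C=C[C@@H](CC(=O)O)OO1 | intermediate
19 | methyl 2-[(3R,6S)-6-methoxy-6-[(14E,16E)-octadeca-14,16-dien-1-yl]-3,6-dihydro-1,2-dioxin-3-yl]acetate (xestin B) | C/C=C/C=C/CCCCCCCCCCCCC[C@@]1(OC)C=C[C@@H](CC(=O)OC)OO1 | target

**Step count**
Total: 8 steps. Longest linear sequence: 7 steps (1, 2, 3, 5, 6, 7, 8); step 4 is a one-step reagent branch. The uncontrolled ketal centre in step 6 caps that step at about half of the cyclised material.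

**Three steps most likely to fail, with fallbacks**

Step 5 (asymmetric peroxidation). Risks are collapse of the β-peroxy enamine to the epoxide, competing 1,6-addition at C5, loss of the acid-sensitive alkoxyallene, and the fact that this enal class is untested. The sense of induction is assigned from the steric-shielding model; the enantiomeric catalyst is equally available if it proves opposite. The fallback sets out from 11 and returns at 17. Enal 11 is treated with anhydrous H2O2 in Et2O and catalytic PPTS at −20 °C. H2O2 adds across the enol-ether bond of the allene (C5 protonated anti to C3) to give (2E,4Z,20E,22E)-6-hydroperoxy-6-methoxytetracosa-2,4,20,22-tetraenal F1, racemic at C6. The same (R)-catalyst then promotes an intramolecular 6-exo oxa-Michael addition of the tethered hydroperoxide to the enal. This closes the dioxine directly, with C3 under catalyst control, to 17 and its C6 epimer 2-[(3R,6R)-6-methoxy-6-[(14E,16E)-octadeca-14,16-dien-1-yl]-3,6-dihydro-1,2-dioxin-3-yl]acetaldehyde F2, which is removed by chromatography.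

Step 6 (ring closure). Risks are trapping of the hydroperoxide by the C1 aldehyde as a 1,2-dioxolan-3-ol, formation of the E-oxocarbenium ion that cannot cyclise, hydrolysis by adventitious water, and an unfavourable C6 ratio. The fallback sets out from 15 and returns at 17. Compound 15 is stirred with PPTS in MeOH at 0 °C, under protic and fully reversible conditions. The perketal is methanolysed, the allene becomes the Z-enone dimethyl ketal and the aldehyde is parked as its dimethyl acetal. The ketone should then take the entropically favoured cyclic peroxyketal, giving (3R,6S)-3-(2,2-dimethoxyethyl)-6-methoxy-6-[(14E,16E)-octadeca-14,16-dien-1-yl]-3,6-dihydro-1,2-dioxine F3 and its epimer (3R,6R)-3-(2,2-dimethoxyethyl)-6-methoxy-6-[(14E,16E)-octadeca-14,16-dien-1-yl]-3,6-dihydro-1,2-dioxine F4. These are separated and F4 is re-equilibrated in the same medium. F3 is then hydrolysed at the acyclic acetal only (AcOH/THF/H2O, 0 °C) to give 17.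

Step 3 (key coupling). Risks are attack through the propargylic terminus of the ambident anion and loss of the alkoxyallene during the mildly acidic collapse of the amino-carbinol. The fallback sets out from 7 and returns at 11. Allene 7 is γ-lithiated as before and quenched with DMF. Neutral aqueous work-up gives (18E,20E)-4-methoxydocosa-2,3,18,20-tetraenal F5, with no acid-triggered elimination needed. Wittig olefination of F5 with Ph3P=CHCHO (toluene, 40 °C) gives the E-enal 11.

**Further compounds**
F1 | step 5 | (2E,4Z,20E,22E)-6-hydroperoxy-6-methoxytetracosa-2,4,20,22-tetraenal | O=C/C=C/C=C\C(OC)(OO)CCCCCCCCCCCCC/C=C/C=C/C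
F2 | step 5 | 2-[(3R,6R)-6-methoxy-6-[(14E,16E)-octadeca-14,16-dien-1-yl]-3,6-dihydro-1,2-dioxin-3-yl]acetaldehyde | C/C=C/C=C/CCCCCCCCCCCCC[C@]1(OC)C=C[C@@H](CC=O)OO1
F3 | step 6 | (3R,6S)-3-(2,2-dimethoxyethyl)-6-methoxy-6-[(14E,16E)-octadeca-14,16-dien-1-yl]-3,6-dihydro-1,2-dioxine | C/C=C/C=C/CCCCCCCCCCCCC[C@@]1(OC)C=C[C@@H](CC(OC)OC)OO1
F4 | step 6 | (3R,6R)-3-(2,2-dimethoxyethyl)-6-methoxy-6-[(14E,16E)-octadeca-14,16-dien-1-yl]-3,6-dihydro-1,2-dioxine | C/C=C/C=C/CCCCCCCCCCCCC[C@]1(OC)C=C[C@@H](CC(OC)OC)OO1
F5 | step 3 | (18E,20E)-4-methoxydocosa-2,3,18,20-tetraenal | O=CC=C=C(OC)CCCCCCCCCCCCC/C=C/C=C/C
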